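The primed benzene ring (C4a', C5', C6', C7', C8', C8a') is built, not substituted: it is cut at C5'–C6' and C7'–C8' into a 3-aryl-4-benzyloxy-6-methyl-2-pyrone-5-carboxylate and 1,1-dimethoxyethene. This exploits the para relationship between C4a', which carries C4', and the methoxylated C7', with the methyl on C5' and the aryl on C8', which is exactly what the union of a pyrone 5-ester with a ketene acetal produces. One cycloaddition, followed by loss of CO2 and methanol, gives the hindered 6,8'-biaryl benzoate with all six ring substituents placed. The precursor already holds the finished unprimed coumarin on pyrone C3; pyrone O4, the future O1', is benzylated so that it can be freed beside four methoxyls.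

Key step: step 8

Remark: the target SMILES defines no configuration at the hindered 6,8' biaryl axis and the molecule has no stereocentre, so the racemate is the goal.

Step 1
Reactants: 1 methyl orsellinate (methyl 2,4-dihydroxy-6-methylbenzoate)
Product: 2 methyl 2-hydroxy-4-methoxy-6-methylbenzoate
Conditions: MeI (1.05 equiv), K2CO3 (1.1 equiv), acetone, rt
Reagents that add atoms: iodomethane, CI
Why: Williamson O-methylation, in which the C4 hydroxyl is the more acidic and accessible one because the C2 hydroxyl is tied up in a hydrogen bond to the ester carbonyl, so one equivalent of MeI should methylate C4–OH only.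

Step 2
Reactants: 2 methyl 2-hydroxy-4-methoxy-6-methylbenzoate
Product: 3 methyl 3-bromo-6-hydroxy-4-methoxy-2-methylbenzoate
Conditions: NBS (1.0 equiv), MeCN, 0 °C to rt
Reagents that add atoms: N-bromosuccinimide, O=C1CCC(=O)N1Br
Why: Electrophilic aromatic bromination, expected at the carbon para to the free hydroxyl and ortho to the methoxyl (between OMe and CH3), since polar conditions favour para attack on phenols over the site lying between the two oxygens.

Step 3
Reactants: 3 methyl 3-bromo-6-hydroxy-4-methoxy-2-methylbenzoate; 4 (triphenylphosphoranylidene)ketene (Bestmann ylide)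
Product: 6 6-bromo-4,7-dimethoxy-5-methyl-2H-chromen-2-one, via aryl ylide ester 5 (not isolated)
Conditions: toluene, reflux
Reagents that add atoms: none
Why: Coumarin synthesis with the Bestmann ylide, in which the phenol adds across the ketene C=C to give a stabilised ester ylide and an intramolecular Wittig reaction at the neighbouring methyl ester carbonyl closes the pyranone while keeping the ester methoxyl as the 4-methoxyl.

Step 4
Reactants: 6 6-bromo-4,7-dimethoxy-5-methyl-2H-chromen-2-one; 7 di-tert-butyl malonate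
Product: 8 di-tert-butyl 2-(4,7-dimethoxy-5-methyl-2-oxo-2H-chromen-6-yl)propanedioate
Conditions: Pd(dba)2 (5 mol %), [HP(tBu)3]BF4 (10 mol %), K3PO4, toluene, 100 °C
Reagents that add atoms: none
Why: Palladium-catalysed α-arylation of a malonate, where the bulky electron-rich P(tBu)3 ligand should allow oxidative addition into the electron-rich, doubly ortho-substituted C6–Br bond and reductive elimination of the soft enolate, while the weak base K3PO4 spares the lactone and the tert-butyl esters can later be removed without hydroxide.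

Step 5
Reactants: 8 di-tert-butyl 2-(4,7-dimethoxy-5-methyl-2-oxo-2H-chromen-6-yl)propanedioate
Product: 9 2-(4,7-dimethoxy-5-methyl-2-oxo-2H-chromen-6-yl)propanedioic acid
Conditions: TFA/CH2Cl2 (1:2), 0 °C to rt; evaporate below 30 °C
Reagents that add atoms: none
Why: Acidolysis of tert-butyl esters (loss of isobutene through the tert-butyl cation) frees the malonic acid without any base that could open the lactone or displace the 4-methoxyl, and at room temperature the arylmalonic acid should not yet decarboxylate.

Step 6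
Reactants: 9 2-(4,7-dimethoxy-5-methyl-2-oxo-2H-chromen-6-yl)propanedioic acid; 10 methyl acetoacetate
Product: 12 methyl 3-(4,7-dimethoxy-5-methyl-2-oxo-2H-chromen-6-yl)-4-hydroxy-6-methyl-2-oxo-2H-pyran-5-carboxylate, via arylmalonyl dichloride 11 (not isolated)
Conditions: (COCl)2 (2.5 equiv), DMF (cat.), CH2Cl2, 0 °C to rt; evaporate; then 10 (1.2 equiv), toluene, 80 °C
Reagents that add atoms: none
Why: Classical 4-hydroxy-2-pyrone synthesis from a substituted malonyl dichloride and a β-keto ester, in which the enol oxygen and the central carbon of methyl acetoacetate are acylated in turn by the two acid chloride groups with loss of two HCl, which fixes the aryl on C3, the hydroxyl on C4, the ester on C5 and the methyl on C6.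

Step 7
Reactants: 12 methyl 3-(4,7-dimethoxy-5-methyl-2-oxo-2H-chromen-6-yl)-4-hydroxy-6-methyl-2-oxo-2H-pyran-5-carboxylate
Product: 13 methyl 4-(benzyloxy)-3-(4,7-dimethoxy-5-methyl-2-oxo-2H-chromen-6-yl)-6-methyl-2-oxo-2H-pyran-5-carboxylate
Conditions: BnBr (1.2 equiv), K2CO3, DMF, rt
Reagents that add atoms: benzyl bromide, BrCc1ccccc1
Why: O-Alkylation of the acidic 4-hydroxy-2-pyrone (a vinylogous carboxylic acid), which under carbonate conditions normally gives the 4-alkoxy-2-pyrone, with C-alkylation excluded by the aryl group on C3; benzyl is chosen because a Lewis acid needed to cleave a methyl ether here could also attack the 4-methoxyl of the finished coumarin.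

Step 8
Reactants: 13 methyl 4-(benzyloxy)-3-(4,7-dimethoxy-5-methyl-2-oxo-2H-chromen-6-yl)-6-methyl-2-oxo-2H-pyran-5-carboxylate; 14 1,1-dimethoxyethene
Product: 17 methyl 2-(benzyloxy)-3-(4,7-dimethoxy-5-methyl-2-oxo-2H-chromen-6-yl)-4-methoxy-6-methylbenzoate, via bicyclic lactone adduct 15 (not isolated), via dimethoxycyclohexadiene 16 (not isolated)
Conditions: 14 (10 equiv), toluene, sealed tube, 140 °C
Reagents that add atoms: none
Why: Inverse-electron-demand Diels–Alder reaction of a 2-pyrone-5-carboxylate with a ketene acetal: the nucleophilic CH2 of 14 attacks pyrone C6, the β-carbon of the C5 ester and δ-carbon of the lactone carbonyl, and the acetal carbon closes onto C3, so the new bonds are C5'–C6' and C7'–C8' (asynchronous, possibly through a zwitterion). The six-membered carbocycle is therefore closed by an intermolecular [4+2] cycloaddition that gives the bridged lactone 15; retro-[4+2] loss of CO2 gives diene 16, which becomes aromatic by 1,2-elimination of methanol. The closest known reactions are the conversions of coumalate and isodehydroacetate esters into 4-alkoxybenzoates with ketene acetals. No stereocentre is created that survives: the two bridgehead centres of 15 vanish on aromatisation and the biaryl axis forms as the racemate. The selectivity needed is regiochemical, and the substrate secures it twice, through the C5 ester that makes C6 the electrophilic terminus and through the C4 benzyloxy group that makes C3 the donor-stabilised terminus, placing the new methoxyl para to the ester. The tetrasubstituted diene with its aryl-shielded C3 is the reason for the excess of 14 and the high temperature.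

Step 9
Reactants: 17 methyl 2-(benzyloxy)-3-(4,7-dimethoxy-5-methyl-2-oxo-2H-chromen-6-yl)-4-methoxy-6-methylbenzoate
Product: 18 methyl 3-(4,7-dimethoxy-5-methyl-2-oxo-2H-chromen-6-yl)-2-hydroxy-4-methoxy-6-methylbenzoate
Conditions: H2 (1 atm), 10% Pd/C, EtOAc, rt
Reagents that add atoms: none
Why: Hydrogenolysis of the aryl benzyl ether, under which the methyl ethers, the esters and the trisubstituted, donor-substituted C3=C4 bond of the 4-methoxycoumarin should be inert at one atmosphere and room temperature.

Step 10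
Reactants: 18 methyl 3-(4,7-dimethoxy-5-methyl-2-oxo-2H-chromen-6-yl)-2-hydroxy-4-methoxy-6-methylbenzoate; 4 (triphenylphosphoranylidene)ketene
Product: 20 4,4',7,7'-tetramethoxy-5,5'-dimethyl-2H,2'H-[6,8'-bichromene]-2,2'-dione (racemic), via aryl ylide ester 19 (not isolated)
Conditions: toluene, reflux
Reagents that add atoms: none
Why: Coumarin synthesis with the Bestmann ylide as in step 3, where addition of the phenol gives ester ylide 19 and intramolecular Wittig olefination of the ortho ester carbonyl forms C3'=C4' with the ester methoxyl retained as the 4'-methoxyl, driven by formation of Ph3PO.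

Compound list
1 | methyl orsellinate (methyl 2,4-dihydroxy-6-methylbenzoate) | Cc1cc(O)cc(O)c1C(=O)OC | starting material
2 | methyl 2-hydroxy-4-methoxy-6-methylbenzoate | COC(=O)c1c(C)cc(OC)cc1O | intermediate
3 | methyl 3-bromo-6-hydroxy-4-methoxy-2-methylbenzoate | COC(=O)c1c(C)c(Br)c(OC)cc1O | intermediate
4 | (triphenylphosphoranylidene)ketene | O=C=C=P(c1ccccc1)(c1ccccc1)c1ccccc1 | starting material
5 | methyl 3-bromo-4-methoxy-2-methyl-6-{[2-(triphenyl-λ5-phosphanylidene)acetyl]oxy}benzoate | COC(=O)c1c(C)c(Br)c(OC)cc1OC(=O)C=P(c1ccccc1)(c1ccccc1)c1ccccc1 | intermediate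
6 | 6-bromo-4,7-dimethoxy-5-methyl-2H-chromen-2-one | COc1cc2oc(=O)cc(OC)c2c(C)c1Br | intermediate
7 | di-tert-butyl malonate | CC(C)(C)OC(=O)CC(=O)OC(C)(C)C | starting material
8 | di-tert-butyl 2-(4,7-dimethoxy-5-methyl-2-oxo-2H-chromen-6-yl)propanedioate | COc1cc2oc(=O)cc(OC)c2c(C)c1C(C(=O)OC(C)(C)C)C(=O)OC(C)(C)C | intermediate
9 | 2-(4,7-dimethoxy-5-methyl-2-oxo-2H-chromen-6-yl)propanedioic acid | COc1cc2oc(=O)cc(OC)c2c(C)c1C(C(=O)O)C(=O)O | intermediate
10 | methyl acetoacetate | COC(=O)CC(C)=O | starting material
11 | 2-(4,7-dimethoxy-5-methyl-2-oxo-2H-chromen-6-yl)propanedioyl dichloride | COc1cc2oc(=O)cc(OC)c2c(C)c1C(C(Cl)=O)C(Cl)=O | intermediate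
12 | methyl 3-(4,7-dimethoxy-5-methyl-2-oxo-2H-chromen-6-yl)-4-hydroxy-6-methyl-2-oxo-2H-pyran-5-carboxylate | COc1cc2oc(=O)cc(OC)c2c(C)c1-c1c(O)c(C(=O)OC)c(C)oc1=O | intermediate
13 | methyl 4-(benzyloxy)-3-(4,7-dimethoxy-5-methyl-2-oxo-2H-chromen-6-yl)-6-methyl-2-oxo-2H-pyran-5-carboxylate | COc1cc2oc(=O)cc(OC)c2c(C)c1-c1c(OCc2ccccc2)c(C(=O)OC)c(C)oc1=O | intermediate
14 | 1,1-dimethoxyethene | C=C(OC)OC | starting material
15 | methyl 5-(benzyloxy)-4-(4,7-dimethoxy-5-methyl-2-oxo-2H-chromen-6-yl)-8,8-dimethoxy-1-methyl-3-oxo-2-oxabicyclo[2.2.2]oct-5-ene-6-carboxylate (racemic) | COC(=O)C1=C(OCc2ccccc2)C3(c4c(OC)cc5oc(=O)cc(OC)c5c4C)C(=O)OC1(C)CC3(OC)OC | intermediate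
16 | methyl 6-(benzyloxy)-5-(4,7-dimethoxy-5-methyl-2-oxo-2H-chromen-6-yl)-4,4-dimethoxy-2-methylcyclohexa-1,5-diene-1-carboxylate | COC(=O)C1=C(C)CC(OC)(OC)C(c2c(OC)cc3oc(=O)cc(OC)c3c2C)=C1OCc1ccccc1 | intermediate
17 | methyl 2-(benzyloxy)-3-(4,7-dimethoxy-5-methyl-2-oxo-2H-chromen-6-yl)-4-methoxy-6-methylbenzoate | COC(=O)c1c(C)cc(OC)c(-c2c(OC)cc3oc(=O)cc(OC)c3c2C)c1OCc1ccccc1 | intermediate
18 | methyl 3-(4,7-dimethoxy-5-methyl-2-oxo-2H-chromen-6-yl)-2-hydroxy-4-methoxy-6-methylbenzoate | COC(=O)c1c(C)cc(OC)c(-c2c(OC)cc3oc(=O)cc(OC)c3c2C)c1O | intermediate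
19 | methyl 3-(4,7-dimethoxy-5-methyl-2-oxo-2H-chromen-6-yl)-4-methoxy-6-methyl-2-{[2-(triphenyl-λ5-phosphanylidene)acetyl]oxy}benzoate | COC(=O)c1c(C)cc(OC)c(-c2c(OC)cc3oc(=O)cc(OC)c3c2C)c1OC(=O)C=P(c1ccccc1)(c1ccccc1)c1ccccc1 | intermediate
20 | 4,4',7,7'-tetramethoxy-5,5'-dimethyl-2H,2'H-[6,8'-bichromene]-2,2'-dione | COc1cc2oc(=O)cc(OC)c2c(C)c1-c1c(OC)cc(C)c2c(OC)cc(=O)oc12 | target

Total step count: 10. Longest linear sequence: 10 steps (1 to 20).

Steps most likely to fail

Step 8. The cycloaddition may not start: the diene is tetrasubstituted, carries a donor on C4, and its C3 terminus is shielded by the twisted, doubly ortho-substituted aryl group, so polymerisation of the ketene acetal could outrun it. The fallback sets out from 1 and 6 and comes back to the route at 20; it forms the biaryl bond by cross-coupling of two coumarins instead of building the ring. Methyl orsellinate 1 would be iodinated between its two hydroxyls (I2, NaHCO3, aqueous THF, 0 °C) to methyl 2,4-dihydroxy-3-iodo-6-methylbenzoate F1. Selective methylation of the C4 hydroxyl (MeI, K2CO3, acetone) would give methyl 2-hydroxy-3-iodo-4-methoxy-6-methylbenzoate F2, and ylide 4 in refluxing toluene would convert it into 8-iodo-4,7-dimethoxy-5-methyl-2H-chromen-2-one F3. Bromide 6 would be borylated (B2pin2, Pd(OAc)2, SPhos, KOAc, dioxane, 90 °C) to 4,7-dimethoxy-5-methyl-6-(4,4,5,5-tetramethyl-1,3,2-dioxaborolan-2-yl)-2H-chromen-2-one F4. Suzuki–Miyaura coupling of F3 with F4 (Pd(OAc)2, SPhos, K3PO4, toluene/water, 100 °C) should then give 20 directly.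

Step 4. Reductive elimination of the bulky malonate from the doubly ortho-substituted arylpalladium intermediate may stall, so that hydrodebromination takes over. The fallback sets out from 6 and comes back at 8; it couples a smaller, neutral carbon nucleophile and adds the second ester afterwards. Negishi-type coupling of 6 with the Reformatsky reagent BrZnCH2CO2tBu (Pd(dba)2, XPhos, THF, 65 °C) should give tert-butyl 2-(4,7-dimethoxy-5-methyl-2-oxo-2H-chromen-6-yl)acetate F5. C-Acylation of its lithium enolate with Boc2O (LiN(SiMe3)2, 2.2 equiv, THF, −78 °C) would then give 8.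

Step 6. Decarboxylation of the arylmalonic acid, or attack of the liberated HCl on the coumarin enol ether, may occur before both acylations are complete. The fallback sets out from 9 and comes back at 12; it assembles the pyrone stepwise from the arylacetic ester. Acid 9 would be decarboxylated on purpose (DMSO, 90 °C) to 2-(4,7-dimethoxy-5-methyl-2-oxo-2H-chromen-6-yl)acetic acid F6 and esterified (Me3SiCHN2, MeOH/toluene, rt) to methyl 2-(4,7-dimethoxy-5-methyl-2-oxo-2H-chromen-6-yl)acetate F7. Acylation of the lithium enolate of F7 (LiN(SiMe3)2, 2.2 equiv, THF, −78 °C) with methyl 3-chloro-3-oxopropanoate should give dimethyl 2-(4,7-dimethoxy-5-methyl-2-oxo-2H-chromen-6-yl)-3-oxopentanedioate F8. C-Acetylation of its unhindered methylene (acetyl chloride, MgCl2, pyridine, CH2Cl2, 0 °C) would give dimethyl 2-acetyl-4-(4,7-dimethoxy-5-methyl-2-oxo-2H-chromen-6-yl)-3-oxopentanedioate F9. Lactonisation of the acetyl enol onto the aryl-bearing ester (p-TsOH cat., toluene, 110 °C) would then give 12.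

Further compounds
F1 | step 8 | methyl 2,4-dihydroxy-3-iodo-6-methylbenzoate | COC(=O)c1c(C)cc(O)c(I)c1O
F2 | step 8 | methyl 2-hydroxy-3-iodo-4-methoxy-6-methylbenzoate | COC(=O)c1c(C)cc(OC)c(I)c1O
F3 | step 8 | 8-iodo-4,7-dimethoxy-5-methyl-2H-chromen-2-one | COc1cc(C)c2c(OC)cc(=O)oc2c1I
F4 | step 8 | 4,7-dimethoxy-5-methyl-6-(4,4,5,5-tetramethyl-1,3,2-dioxaborolan-2-yl)-2H-chromen-2-one | COc1cc2oc(=O)cc(OC)c2c(C)c1B1OC(C)(C)C(C)(C)O1
F5 | step 4 | tert-butyl 2-(4,7-dimethoxy-5-methyl-2-oxo-2H-chromen-6-yl)acetate | COc1cc2oc(=O)cc(OC)c2c(C)c1CC(=O)OC(C)(C)C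
F6 | step 6 | 2-(4,7-dimethoxy-5-methyl-2-oxo-2H-chromen-6-yl)acetic acid | COc1cc2oc(=O)cc(OC)c2c(C)c1CC(=O)O
F7 | step 6 | methyl 2-(4,7-dimethoxy-5-methyl-2-oxo-2H-chromen-6-yl)acetate | COc1cc2oc(=O)cc(OC)c2c(C)c1CC(=O)OC
F8 | step 6 | dimethyl 2-(4,7-dimethoxy-5-methyl-2-oxo-2H-chromen-6-yl)-3-oxopentanedioate | COc1cc2oc(=O)cc(OC)c2c(C)c1C(C(=O)OC)C(=O)CC(=O)OC
F9 | step 6 | dimethyl 2-acetyl-4-(4,7-dimethoxy-5-methyl-2-oxo-2H-chromen-6-yl)-3-oxopentanedioate | COc1cc2oc(=O)cc(OC)c2c(C)c1C(C(=O)OC)C(=O)C(C(C)=O)C(=O)OC
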